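The vessel was a closed, stirred flask of constant volume at one temperature, and this is what ran in it.

    substrate → intermediate (k1 = 6.7 × 10⁻⁴ /s)
    first nucleophile + intermediate → target (k2 = 0.067 /M/s)
    second nucleophile + intermediate → other capture product (k3 = 0.13 /M/s)
    intermediate → solvolysis product (k4 = 0.12 /s)
    first nucleophile + protic impurity → quenched reagent (k5 = 0.0061 /M/s)
    2 first nucleophile → self-condensation product (k6 = 0.0010 /M/s)

substrate 0.50 M; first nucleophile 0.800 equiv; second nucleophile 1.00 equiv; protic impurity 0.0500 M; time 10 h

- for a step with 2 of a species take k times the square, and two of it per event
- the reaction counts as stopped when no species that holds the substrate changes by six tenths of a point or more over the second half of the time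
- run time (flask): 10 h

- which holds at 10 h: what has brought the reaction to rest, or that it has not come to rest (the second nucleophile has run out first / the first nucleophile has run out first / it is still moving / all of the substrate has reacted)
- part of the substrate gone at 10 h
- the target standing at 10 h, as a percentage of the substrate charged
- the solvolysis product standing at 10 h, as a percentage of the substrate charged
- the other capture product standing at 10 h, as a percentage of the substrate charged

I built the flask up one process at a time. With the first step by itself the substrate had a half-life of 0.29 h, short against 10 h, so I expected it to be gone at the asked time. Adding solvolysis gave the intermediate a lifetime of 8.33 s, far shorter than the substrate's half-life, so I expected the intermediate to stay small and each moment to be a choice between its exits.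

Adding the second nucleophile opened another exit, and the choice became a number:

capture ratio = 0.13 /M/s × 0.500 M / 0.12 /s = 0.542

I called this the capture ratio: the rate at which the second nucleophile takes the intermediate over the rate at which solvolysis takes it, at the charged amount of second nucleophile. It is a selectivity factor, and it counts the other capture product made per solvolysis product made. At that charge it gave the other capture product 35.1 % of the two. That draws on the second nucleophile, whose charge matched the substrate's, so I held 82.5 % of it on average:

ratio over the run = 0.542 × 82.5 % = 0.447

Last came the first nucleophile, a third exit worth 0.223 of solvolysis at its charge. It drew on the other two exits alike, so at a given amount of second nucleophile the ratio between them stood. Its own first half-life by self-condensation alone was 0.347 h, and its half-life by the protic impurity alone was 0.63 h, the latter with the other concentrations held at their charge. Set beside the substrate's 0.29 h, these meant I expected it to fall while the intermediate was still being made, and I committed to no number for the target.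

The forecast said all of the substrate has reacted, with conversion 100 %, target 6.9 %, solvolysis product 64 % and other capture product 29.1 %, on the ground that “Solvolysis dominates and the second nucleophile takes a steady share”. Its target figure is one I had not reckoned.

The simulation gave all of the substrate has reacted, with conversion 100 %, target 6.90 %, solvolysis product 63.9 % and other capture product 29.2 %.

In this flask the reading of other capture product over solvolysis product was 0.457, with 71 % of the second nucleophile left at 10.0 h. I took the same reckoning to the neighbouring flask, charged with 2.50 equiv of second nucleophile, other charges and time held. Its capture ratio was 1.35, its share 57.5 %, and the draw on its larger charge gave 1.20 over the run. That neighbouring flask read 1.21, with other capture product at 52.1 % against solvolysis product at 43.1 %.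

The constants used here are made up; what happens was integrated by code.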